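## Retrosynthetic overview

1. Numbering used below: C1 (quaternary, methyl C15), C2 (OBz), C3, C4, C5 (methyl C16)=C6, C7 (lactone O), C8=C17 (methyl C18), C19 (lactone C=O), C9, C10, C11 (methyl C20)=C12, C13 (C=O), C14 (OAc).
2. Last bond, C7–C8: Ni/Cr-mediated addition of a C8 enol triflate to a C7 (Z)-enal with in-situ lactonisation closes the 10-membered ring and the butenolide together.
3. Before that: C8 triflate from a C8 aldehyde (Roskamp homologation, enol triflation); C4–C5 by B-alkyl Suzuki coupling of a C3=C4 vinyl group with (Z)-3-iodobut-2-en-1-ol; C11=C12 and C13–O by Schenck ene transposition of the cycloadduct C12=C13 alkene.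
4. C2: CBS reduction of a vinyl ketone made from the cycloadduct aldehyde.
5. First: ring A by a catalytic asymmetric Diels–Alder of an (E)-2-methylpent-2-enal with a (1E,3E)-1-silyloxypenta-1,3-diene (sets C1, C10, C14). Ring order: ring A, then the 10-membered ring and the butenolide in one step.

Assumption: the chiral catalysts and ligand (IDPi acid, CBS oxazaborolidine, oxazoline–sulfonamide) and methyl 2-diazopropanoate are taken as stock reagents; their preparation is not counted.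

## Route

Step 1
Reactants: 1 3-[(tert-butyldimethylsilyl)oxy]propanal + 2 2-(triphenylphosphoranylidene)propanal
Product: 3 (E)-5-[(tert-butyldimethylsilyl)oxy]-2-methylpent-2-enal
Conditions: toluene, 80 °C, 16 h
Reagents that add atoms: none
Why: Wittig olefination with a stabilised formyl ylide gives the (E)-trisubstituted enal selectively.

Step 2
Reactants: 4 (E)-pent-2-enal
Product: 5 (1E,3E)-1-(trimethylsilyloxy)penta-1,3-diene
Conditions: Me3SiCl, Et3N, ZnCl2 (2 mol %), Et2O/toluene, 40 °C; distillation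
Reagents that add atoms: chlorotrimethylsilane C[Si](C)(C)Cl
Why: Silyl dienol ether formation by γ-deprotonation and O-silylation gives mainly the (1E,3E)-diene; minor Z isomers cannot reach the s-cis form and stay inert in step 3.

Step 3
Reactants: 3 (E)-5-[(tert-butyldimethylsilyl)oxy]-2-methylpent-2-enal + 5 (1E,3E)-1-(trimethylsilyloxy)penta-1,3-diene
Product: 7 (1S,2R,5S,6R)-6-[2-(tert-butyldimethylsilyloxy)ethyl]-2-hydroxy-1,5-dimethylcyclohex-3-ene-1-carbaldehyde, via trimethylsilyl ether 6 (not isolated)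
Conditions: 5 (3 equiv), IDPi acid [imidodiphosphorimidate from two 3,3′-bis(3,5-bis(trifluoromethyl)phenyl)-BINOL units, N-SO2CF3 groups] (5 mol %; the enantiomer that delivers the (1S,2R,5S,6R)-cycloadduct), toluene, −60 → −40 °C, 72 h; then aq. citric acid, THF, 0 °C
Reagents that add atoms: none
Why: Proposed new method: a silylium–IDPi ion pair (formed in situ from the acid and 5) binds the aldehyde oxygen of 3 and lowers its LUMO, the nucleophilic C11 terminus of the silyl dienol ether attacks the enal β-carbon (C10) in an asynchronous endo Diels–Alder transition state so that OSi and CHO end up cis while the (E)-enal geometry places the C9 chain trans to CHO, and the confined chiral anion leaves only the C1-Re/C10-Si face open, fixing C1, C10 and C14 (C11 is flattened later); the closest known reaction types are the IDPi/silylium-catalysed Diels–Alder of α,β-unsaturated esters with dienes and the chiral boron-Lewis-acid Diels–Alder of 2-alkylacroleins, neither shown for an acyclic trisubstituted enal with a 1-silyloxy-4-alkyl diene.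

Step 4
Reactants: 7 (1S,2R,5S,6R)-6-[2-(tert-butyldimethylsilyloxy)ethyl]-2-hydroxy-1,5-dimethylcyclohex-3-ene-1-carbaldehyde
Product: 8 (1R,4S,5R,6S)-5-[2-(tert-butyldimethylsilyloxy)ethyl]-6-formyl-4,6-dimethylcyclohex-2-en-1-yl acetate
Conditions: Ac2O, DMAP (cat.), pyridine, CH2Cl2, 0 °C → rt
Reagents that add atoms: acetic anhydride CC(=O)OC(C)=O
Why: DMAP-catalysed acylation of the hindered secondary alcohol; the α-quaternary aldehyde cannot enolise or eliminate.

Step 5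
Reactants: 8 (1R,4S,5R,6S)-5-[2-(tert-butyldimethylsilyloxy)ethyl]-6-formyl-4,6-dimethylcyclohex-2-en-1-yl acetate
Product: 9 (1R,4S,5R,6R)-5-[2-(tert-butyldimethylsilyloxy)ethyl]-6-(1-hydroxyprop-2-en-1-yl)-4,6-dimethylcyclohex-2-en-1-yl acetate (both carbinol epimers)
Conditions: CH2=CHMgBr (1.3 equiv), THF, −78 °C; aq. NH4Cl at −78 °C
Reagents that add atoms: vinylmagnesium bromide C=C[Mg]Br
Why: Grignard 1,2-addition is far faster to the aldehyde than to the acetate at −78 °C, and the C2 epimer ratio is irrelevant because step 6 removes that centre.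

Step 6
Reactants: 9 (1R,4S,5R,6R)-5-[2-(tert-butyldimethylsilyloxy)ethyl]-6-(1-hydroxyprop-2-en-1-yl)-4,6-dimethylcyclohex-2-en-1-yl acetate
Product: 10 (1R,4S,5R,6S)-6-acryloyl-5-[2-(tert-butyldimethylsilyloxy)ethyl]-4,6-dimethylcyclohex-2-en-1-yl acetate
Conditions: Dess–Martin periodinane, NaHCO3, CH2Cl2, 0 °C → rt; used at once
Reagents that add atoms: none
Why: Dess–Martin oxidation converges both epimers on one vinyl ketone that cannot enolise toward the quaternary C1.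

Step 7
Reactants: 10 (1R,4S,5R,6S)-6-acryloyl-5-[2-(tert-butyldimethylsilyloxy)ethyl]-4,6-dimethylcyclohex-2-en-1-yl acetate
Product: 11 (1R,4S,5R,6R)-5-[2-(tert-butyldimethylsilyloxy)ethyl]-6-[(1S)-1-hydroxyprop-2-en-1-yl]-4,6-dimethylcyclohex-2-en-1-yl acetate
Conditions: (R)-2-methyl-CBS-oxazaborolidine (0.3 equiv), catecholborane (2 equiv), toluene, −78 °C; MeOH quench
Reagents that add atoms: none
Why: Corey–Bakshi–Shibata reduction: the quaternary C1 is the large group and vinyl the small one, so the (R)-catalyst delivers hydride to give the (S)-carbinol at C2 under reagent control, with 1,2-selectivity at low temperature.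

Step 8
Reactants: 11 (1R,4S,5R,6R)-5-[2-(tert-butyldimethylsilyloxy)ethyl]-6-[(1S)-1-hydroxyprop-2-en-1-yl]-4,6-dimethylcyclohex-2-en-1-yl acetate
Product: 12 (1S)-1-[(1R,2R,5S,6R)-2-acetoxy-6-[2-(tert-butyldimethylsilyloxy)ethyl]-1,5-dimethylcyclohex-3-en-1-yl]prop-2-en-1-yl benzoate
Conditions: BzCl, DMAP, pyridine, CH2Cl2, rt → 40 °C
Reagents that add atoms: benzoyl chloride O=C(Cl)c1ccccc1
Why: Nucleophile-catalysed O-benzoylation installs the C2 ester of the target with retention.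

Step 9
Reactants: 12 (1S)-1-[(1R,2R,5S,6R)-2-acetoxy-6-[2-(tert-butyldimethylsilyloxy)ethyl]-1,5-dimethylcyclohex-3-en-1-yl]prop-2-en-1-yl benzoate
Product: 14 (1S)-1-[(1R,2S,3S,6R)-2-acetoxy-6-[2-(tert-butyldimethylsilyloxy)ethyl]-3-hydroxy-1,5-dimethylcyclohex-4-en-1-yl]prop-2-en-1-yl benzoate, via hydroperoxide 13 (not isolated)
Conditions: O2, tetraphenylporphyrin (1 mol %), 590 nm LEDs, CH2Cl2, −10 °C; then PPh3
Reagents that add atoms: dioxygen O=O
Why: Schenck ene reaction: singlet oxygen bonds to C13 on the face of the pseudoaxial tertiary allylic H at C11 and abstracts it (the H on the acetoxy-bearing C14 is pseudoequatorial and deactivated; the monosubstituted vinyl group is inert), moving the alkene to C11=C12, and phosphine reduces the hydroperoxide; the temporary C13 centre is oxidised away in step 13.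

Step 10
Reactants: 15 but-2-yn-1-ol
Product: 17 (Z)-3-iodobut-2-en-1-ol, via cyclic alkenylalanate 16 (not isolated)
Conditions: NaAlH2(OCH2CH2OCH3)2, THF, 0 °C → rt; then I2, −78 → 0 °C
Reagents that add atoms: iodine [I][I]
Why: Hydroxyl-directed trans-hydroalumination of the propargylic alcohol and iodinolysis with retention give the (Z)-iodide, which fixes the C5=C6 geometry.

Step 11
Reactants: 14 (1S)-1-[(1R,2S,3S,6R)-2-acetoxy-6-[2-(tert-butyldimethylsilyloxy)ethyl]-3-hydroxy-1,5-dimethylcyclohex-4-en-1-yl]prop-2-en-1-yl benzoate + 17 (Z)-3-iodobut-2-en-1-ol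
Product: 19 (1S,4Z)-1-[(1R,2S,3S,6R)-2-acetoxy-6-[2-(tert-butyldimethylsilyloxy)ethyl]-3-hydroxy-1,5-dimethylcyclohex-4-en-1-yl]-6-hydroxy-4-methylhex-4-en-1-yl benzoate, via alkylborane 18 (not isolated)
Conditions: 9-BBN (3 equiv), THF, 0 °C → rt; then 17, PdCl2(dppf) (5 mol %), AsPh3, Cs2CO3, DMF/H2O, rt
Reagents that add atoms: none
Why: Anti-Markovnikov hydroboration of the terminal vinyl group (9-BBN leaves the trisubstituted ring alkene alone; any O–B borinate is hydrolysed in the basic medium) followed by B-alkyl Suzuki–Miyaura coupling with retention of the (Z)-iodide geometry forms C4–C5.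

Step 12
Reactants: 19 (1S,4Z)-1-[(1R,2S,3S,6R)-2-acetoxy-6-[2-(tert-butyldimethylsilyloxy)ethyl]-3-hydroxy-1,5-dimethylcyclohex-4-en-1-yl]-6-hydroxy-4-methylhex-4-en-1-yl benzoate
Product: 20 (1S,4Z)-1-[(1R,2S,3S,6R)-2-acetoxy-3-hydroxy-6-(2-hydroxyethyl)-1,5-dimethylcyclohex-4-en-1-yl]-6-hydroxy-4-methylhex-4-en-1-yl benzoate
Conditions: HF·pyridine, pyridine, THF, 0 °C → rt
Reagents that add atoms: none
Why: Buffered fluoride cleaves the primary silyl ether without touching the esters; the trans-diaxial C13-OH/C14-OAc pair cannot undergo acyl migration.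

Step 13
Reactants: 20 (1S,4Z)-1-[(1R,2S,3S,6R)-2-acetoxy-3-hydroxy-6-(2-hydroxyethyl)-1,5-dimethylcyclohex-4-en-1-yl]-6-hydroxy-4-methylhex-4-en-1-yl benzoate
Product: 21 (1S,4Z)-1-[(1R,2S,6R)-2-acetoxy-1,5-dimethyl-3-oxo-6-(2-oxoethyl)cyclohex-4-en-1-yl]-4-methyl-6-oxohex-4-en-1-yl benzoate
Conditions: Dess–Martin periodinane (5 equiv), NaHCO3, CH2Cl2, 0 °C → rt
Reagents that add atoms: none
Why: One buffered Dess–Martin oxidation converts the three alcohols into the ring A enone, the (Z)-enal and the saturated C8 aldehyde without alkene isomerisation.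

Step 14
Reactants: 21 (1S,4Z)-1-[(1R,2S,6R)-2-acetoxy-1,5-dimethyl-3-oxo-6-(2-oxoethyl)cyclohex-4-en-1-yl]-4-methyl-6-oxohex-4-en-1-yl benzoate
Product: 22 methyl 4-[(1R,5S,6R)-5-acetoxy-6-[(1S,4Z)-1-(benzoyloxy)-4-methyl-6-oxohex-4-en-1-yl]-2,6-dimethyl-4-oxocyclohex-2-en-1-yl]-2-methyl-3-oxobutanoate (epimers at the ester α-carbon)
Conditions: methyl 2-diazopropanoate (1.3 equiv), SnCl2 (15 mol %), CH2Cl2, 0 °C → rt
Reagents that add atoms: methyl 2-diazopropanoate CC(=[N+]=[N-])C(=O)OC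
Why: Roskamp homologation: the diazo ester adds to the Lewis-acid-activated unhindered saturated aldehyde, then a 1,2-hydride shift with loss of N2 gives the β-keto ester, while the conjugated β,β-disubstituted enal and the enone are much less electrophilic.

Step 15
Reactants: 22 methyl 4-[(1R,5S,6R)-5-acetoxy-6-[(1S,4Z)-1-(benzoyloxy)-4-methyl-6-oxohex-4-en-1-yl]-2,6-dimethyl-4-oxocyclohex-2-en-1-yl]-2-methyl-3-oxobutanoate
Product: 23 methyl (2Z)-4-[(1R,5S,6R)-5-acetoxy-6-[(1S,4Z)-1-(benzoyloxy)-4-methyl-6-oxohex-4-en-1-yl]-2,6-dimethyl-4-oxocyclohex-2-en-1-yl]-2-methyl-3-(trifluoromethanesulfonyloxy)but-2-enoate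
Conditions: (CF3SO2)2O, Et3N, LiOSO2CF3, CH2Cl2, 0 °C
Reagents that add atoms: trifluoromethanesulfonic anhydride O=S(=O)(OS(=O)(=O)C(F)(F)F)C(F)(F)F
Why: Soft enolisation gives the lithium-chelated (Z)-enolate of the β-keto ester only (the most acidic site), and O-sulfonylation gives the (Z)-enol triflate with the triflate cis to the ester.

Step 16
Reactants: 23 methyl (2Z)-4-[(1R,5S,6R)-5-acetoxy-6-[(1S,4Z)-1-(benzoyloxy)-4-methyl-6-oxohex-4-en-1-yl]-2,6-dimethyl-4-oxocyclohex-2-en-1-yl]-2-methyl-3-(trifluoromethanesulfonyloxy)but-2-enoate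
Product: 25 CNP0194180.3, (1R,2S,5Z,7R,10R,14S)-14-acetoxy-2-benzoyloxy-13-oxo-5,8(17),11-triene 19,7-lactone (numbering of the overview), via hydroxy ester 24 (not isolated)
Conditions: CrCl2 (8 equiv), NiCl2 (0.3 equiv), Kishi-type (S)-oxazoline–sulfonamide ligand (8.8 equiv; antipode if a test run shows the opposite sense), Et3N, THF, 2 mM, slow addition, rt; then PPTS (cat.), CH2Cl2
Reagents that add atoms: none
Why: Nozaki–Hiyama–Kishi macrocyclisation: zerovalent nickel inserts into the enol triflate, transmetalation gives an alkenylchromium that adds 1,2 only to the aldehyde (ketone, enone and esters are tolerated), the alkoxide closes onto the cis ester to form the butenolide, and the chiral sulfonamide on chromium is relied on to set C7 (R).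

## Compound list

1 | 3-[(tert-butyldimethylsilyl)oxy]propanal | O=CCCO[Si](C)(C)C(C)(C)C | starting material
2 | 2-(triphenylphosphoranylidene)propanal | CC(C=O)=P(c1ccccc1)(c1ccccc1)c1ccccc1 | starting material
3 | (E)-5-[(tert-butyldimethylsilyl)oxy]-2-methylpent-2-enal | O=C/C(C)=C/CCO[Si](C)(C)C(C)(C)C | intermediate
4 | (E)-pent-2-enal | CC/C=C/C=O | starting material
5 | (1E,3E)-1-(trimethylsilyloxy)penta-1,3-diene | C/C=C/C=C/O[Si](C)(C)C | intermediate
6 | (1S,2R,5S,6R)-6-[2-(tert-butyldimethylsilyloxy)ethyl]-1,5-dimethyl-2-(trimethylsilyloxy)cyclohex-3-ene-1-carbaldehyde | C[Si](C)(C)O[C@@H]1C=C[C@H](C)[C@@H](CCO[Si](C)(C)C(C)(C)C)[C@]1(C)C=O | intermediate (not isolated)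
7 | (1S,2R,5S,6R)-6-[2-(tert-butyldimethylsilyloxy)ethyl]-2-hydroxy-1,5-dimethylcyclohex-3-ene-1-carbaldehyde | O[C@@H]1C=C[C@H](C)[C@@H](CCO[Si](C)(C)C(C)(C)C)[C@]1(C)C=O | intermediate
8 | (1R,4S,5R,6S)-5-[2-(tert-butyldimethylsilyloxy)ethyl]-6-formyl-4,6-dimethylcyclohex-2-en-1-yl acetate | CC(=O)O[C@@H]1C=C[C@H](C)[C@@H](CCO[Si](C)(C)C(C)(C)C)[C@]1(C)C=O | intermediate
9 | (1R,4S,5R,6R)-5-[2-(tert-butyldimethylsilyloxy)ethyl]-6-(1-hydroxyprop-2-en-1-yl)-4,6-dimethylcyclohex-2-en-1-yl acetate (carbinol epimers) | CC(=O)O[C@@H]1C=C[C@H](C)[C@@H](CCO[Si](C)(C)C(C)(C)C)[C@]1(C)C(O)C=C | intermediate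
10 | (1R,4S,5R,6S)-6-acryloyl-5-[2-(tert-butyldimethylsilyloxy)ethyl]-4,6-dimethylcyclohex-2-en-1-yl acetate | CC(=O)O[C@@H]1C=C[C@H](C)[C@@H](CCO[Si](C)(C)C(C)(C)C)[C@]1(C)C(=O)C=C | intermediate
11 | (1R,4S,5R,6R)-5-[2-(tert-butyldimethylsilyloxy)ethyl]-6-[(1S)-1-hydroxyprop-2-en-1-yl]-4,6-dimethylcyclohex-2-en-1-yl acetate | CC(=O)O[C@@H]1C=C[C@H](C)[C@@H](CCO[Si](C)(C)C(C)(C)C)[C@]1(C)[C@@H](O)C=C | intermediate
12 | (1S)-1-[(1R,2R,5S,6R)-2-acetoxy-6-[2-(tert-butyldimethylsilyloxy)ethyl]-1,5-dimethylcyclohex-3-en-1-yl]prop-2-en-1-yl benzoate | CC(=O)O[C@@H]1C=C[C@H](C)[C@@H](CCO[Si](C)(C)C(C)(C)C)[C@]1(C)[C@@H](OC(=O)c1ccccc1)C=C | intermediate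
13 | (1S)-1-[(1R,2S,3S,6R)-2-acetoxy-6-[2-(tert-butyldimethylsilyloxy)ethyl]-3-hydroperoxy-1,5-dimethylcyclohex-4-en-1-yl]prop-2-en-1-yl benzoate | CC(=O)O[C@@H]1[C@@H](OO)C=C(C)[C@@H](CCO[Si](C)(C)C(C)(C)C)[C@]1(C)[C@@H](OC(=O)c1ccccc1)C=C | intermediate (not isolated)
14 | (1S)-1-[(1R,2S,3S,6R)-2-acetoxy-6-[2-(tert-butyldimethylsilyloxy)ethyl]-3-hydroxy-1,5-dimethylcyclohex-4-en-1-yl]prop-2-en-1-yl benzoate | CC(=O)O[C@@H]1[C@@H](O)C=C(C)[C@@H](CCO[Si](C)(C)C(C)(C)C)[C@]1(C)[C@@H](OC(=O)c1ccccc1)C=C | intermediate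
15 | but-2-yn-1-ol | CC#CCO | starting material
16 | sodium 2,2-bis(2-methoxyethoxy)-3-methyl-2,5-dihydro-1,2-oxaluminol-2-uide (cyclic (Z)-alkenylalanate) | [Na+].CC1=CCO[Al-]1(OCCOC)OCCOC | intermediate (not isolated)
17 | (Z)-3-iodobut-2-en-1-ol | C/C(I)=C/CO | intermediate
18 | (1S)-1-[(1R,2S,3S,6R)-2-acetoxy-6-[2-(tert-butyldimethylsilyloxy)ethyl]-3-hydroxy-1,5-dimethylcyclohex-4-en-1-yl]-3-(9-borabicyclo[3.3.1]nonan-9-yl)propyl benzoate | CC(=O)O[C@@H]1[C@@H](O)C=C(C)[C@@H](CCO[Si](C)(C)C(C)(C)C)[C@]1(C)[C@@H](OC(=O)c1ccccc1)CCB1C2CCCC1CCC2 | intermediate (not isolated)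
19 | (1S,4Z)-1-[(1R,2S,3S,6R)-2-acetoxy-6-[2-(tert-butyldimethylsilyloxy)ethyl]-3-hydroxy-1,5-dimethylcyclohex-4-en-1-yl]-6-hydroxy-4-methylhex-4-en-1-yl benzoate | CC(=O)O[C@@H]1[C@@H](O)C=C(C)[C@@H](CCO[Si](C)(C)C(C)(C)C)[C@]1(C)[C@@H](OC(=O)c1ccccc1)CC/C(C)=C\CO | intermediate
20 | (1S,4Z)-1-[(1R,2S,3S,6R)-2-acetoxy-3-hydroxy-6-(2-hydroxyethyl)-1,5-dimethylcyclohex-4-en-1-yl]-6-hydroxy-4-methylhex-4-en-1-yl benzoate | CC(=O)O[C@@H]1[C@@H](O)C=C(C)[C@@H](CCO)[C@]1(C)[C@@H](OC(=O)c1ccccc1)CC/C(C)=C\CO | intermediate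
21 | (1S,4Z)-1-[(1R,2S,6R)-2-acetoxy-1,5-dimethyl-3-oxo-6-(2-oxoethyl)cyclohex-4-en-1-yl]-4-methyl-6-oxohex-4-en-1-yl benzoate | CC(=O)O[C@@H]1C(=O)C=C(C)[C@@H](CC=O)[C@]1(C)[C@@H](OC(=O)c1ccccc1)CC/C(C)=C\C=O | intermediate
22 | methyl 4-[(1R,5S,6R)-5-acetoxy-6-[(1S,4Z)-1-(benzoyloxy)-4-methyl-6-oxohex-4-en-1-yl]-2,6-dimethyl-4-oxocyclohex-2-en-1-yl]-2-methyl-3-oxobutanoate (epimers at the ester α-carbon) | CC(=O)O[C@@H]1C(=O)C=C(C)[C@@H](CC(=O)C(C)C(=O)OC)[C@]1(C)[C@@H](OC(=O)c1ccccc1)CC/C(C)=C\C=O | intermediate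
23 | methyl (2Z)-4-[(1R,5S,6R)-5-acetoxy-6-[(1S,4Z)-1-(benzoyloxy)-4-methyl-6-oxohex-4-en-1-yl]-2,6-dimethyl-4-oxocyclohex-2-en-1-yl]-2-methyl-3-(trifluoromethanesulfonyloxy)but-2-enoate | CC(=O)O[C@@H]1C(=O)C=C(C)[C@@H](C/C(OS(=O)(=O)C(F)(F)F)=C(\C)C(=O)OC)[C@]1(C)[C@@H](OC(=O)c1ccccc1)CC/C(C)=C\C=O | intermediate
24 | ring-opened hydroxy methyl ester of 25 (10-membered carbocycle, 7R-OH, (Z)-C8=C17(CH3)CO2CH3) | CC(=O)O[C@@H]1C(=O)C=C(C)[C@H]2C/C(=C(\C)C(=O)OC)[C@H](O)/C=C(/C)CC[C@H](OC(=O)c3ccccc3)[C@@]21C | intermediate (not isolated)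
25 | CNP0194180.3, (1R,2S,5Z,7R,10R,14S)-14-acetoxy-2-benzoyloxy-13-oxo-5,8(17),11-triene 19,7-lactone | CC(=O)O[C@@H]1C(=O)C=C(C)[C@H]2CC3=C(C)C(=O)O[C@@H]3/C=C(/C)CC[C@H](OC(=O)c3ccccc3)[C@@]21C | target

## Step count and risks

Total step count: 16. Longest linear sequence: 14 (steps 1, 3–9, 11–16).

Steps most likely to fail:

**Step 3 (the proposed new cycloaddition).** The risks are low reactivity of the trisubstituted enal, competing 1,2-attack at the aldehyde carbon (oxa-[4+2] or vinylogous aldol), and an unknown level of induction. The fallback uses known chemistry, sets out from 3 and 5 and returns at 8. The cycloaddition is run without a chiral catalyst (AlEt2Cl, CH2Cl2, −78 °C, the standard Lewis-acid endo Diels–Alder of 2-alkyl enals with 1-silyloxydienes), giving the racemic trimethylsilyl ether F1. The same citric acid work-up gives the racemic hydroxy aldehyde F2. A lipase-catalysed acylative kinetic resolution (Burkholderia cepacia lipase, vinyl acetate, MTBE, 30 °C; lipase chosen from a standard panel) is then expected, from the Kazlauskas preference with the quaternary side as large group, to acetylate the (2R)-alcohol. This delivers acetate 8 directly (at most 50 %), and the unreacted enantiomer is discarded.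

**Step 9 (Schenck ene).** The cis-disubstituted alkene, deactivated by the allylic acetate, may react too slowly or abstract the wrong hydrogen. The fallback sets out from 12 and returns at 14. mCPBA (NaHCO3, CH2Cl2, 0 °C) epoxidises only the ring alkene, anti to the pseudoaxial acetoxy group, giving the β-epoxide F3. Me3SiOSO2CF3/DBU (toluene, 0 °C → rt) opens it at C12 and eliminates the anti-periplanar H at C11, giving the allylic trimethylsilyl ether F4. Aqueous citric acid then frees alcohol 14.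

**Step 16 (macrocyclisation).** Closure of the 10-membered ring, C7 selectivity and tolerance of the α-acetoxy enone toward CrCl2 are all uncertain. The fallback sets out from 21 and returns at 25.
- A stabilised-ylide Wittig reaction at the saturated aldehyde, with methyl 2-(triphenylphosphoranylidene)-3-(trimethylsilyl)propanoate (CH2Cl2, rt), gives the allylsilane F5.
- BF3·OEt2 (CH2Cl2, −78 °C, high dilution) triggers an intramolecular Hosomi–Sakurai allylation of the (Z)-enal, giving the open hydroxy ester F6.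
- F6 lactonises in the same flask to the α-methylene lactone F7. The 7R diastereomer is separated here; C7 is not controlled in this fallback.
- RhCl3·3H2O (EtOH, 70 °C) moves the exocyclic alkene into the ring to give 25.

## Further compounds

F1 | step 3 | racemic (1S,2R,5S,6R)/(1R,2S,5R,6S)-6-[2-(tert-butyldimethylsilyloxy)ethyl]-1,5-dimethyl-2-(trimethylsilyloxy)cyclohex-3-ene-1-carbaldehyde | C[Si](C)(C)O[C@@H]1C=C[C@H](C)[C@@H](CCO[Si](C)(C)C(C)(C)C)[C@]1(C)C=O.C[Si](C)(C)O[C@H]1C=C[C@@H](C)[C@H](CCO[Si](C)(C)C(C)(C)C)[C@@]1(C)C=O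
F2 | step 3 | racemic (1S,2R,5S,6R)/(1R,2S,5R,6S)-6-[2-(tert-butyldimethylsilyloxy)ethyl]-2-hydroxy-1,5-dimethylcyclohex-3-ene-1-carbaldehyde | O[C@@H]1C=C[C@H](C)[C@@H](CCO[Si](C)(C)C(C)(C)C)[C@]1(C)C=O.O[C@H]1C=C[C@@H](C)[C@H](CCO[Si](C)(C)C(C)(C)C)[C@@]1(C)C=O
F3 | step 9 | 12,13-epoxide of benzoate 12, epoxide oxygen anti to the C14 acetoxy group | CC(=O)O[C@@H]1[C@H]2O[C@H]2[C@H](C)[C@@H](CCO[Si](C)(C)C(C)(C)C)[C@]1(C)[C@@H](OC(=O)c1ccccc1)C=C
F4 | step 9 | C13 trimethylsilyl ether of alcohol 14 | CC(=O)O[C@@H]1[C@@H](O[Si](C)(C)C)C=C(C)[C@@H](CCO[Si](C)(C)C(C)(C)C)[C@]1(C)[C@@H](OC(=O)c1ccccc1)C=C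
F5 | step 16 | methyl (2Z)-4-[(1R,5S,6R)-5-acetoxy-6-[(1S,4Z)-1-(benzoyloxy)-4-methyl-6-oxohex-4-en-1-yl]-2,6-dimethyl-4-oxocyclohex-2-en-1-yl]-2-[(trimethylsilyl)methyl]but-2-enoate | CC(=O)O[C@@H]1C(=O)C=C(C)[C@@H](C/C=C(/C(=O)OC)C[Si](C)(C)C)[C@]1(C)[C@@H](OC(=O)c1ccccc1)CC/C(C)=C\C=O
F6 | step 16 | macrocyclic hydroxy ester with C7-OH, C8-H and exocyclic methyl acrylate unit (C8 epimers) | CC(=O)O[C@@H]1C(=O)C=C(C)[C@H]2CC(C(=C)C(=O)OC)[C@H](O)/C=C(/C)CC[C@H](OC(=O)c3ccccc3)[C@@]21C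
F7 | step 16 | α-methylene-γ-butyrolactone isomer of 25 (C8-H, C17=CH2, C8 epimers) | CC(=O)O[C@@H]1C(=O)C=C(C)[C@H]2CC3C(=C)C(=O)O[C@@H]3/C=C(/C)CC[C@H](OC(=O)c3ccccc3)[C@@]21C
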